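**Plan**

- Numbering: C1 (thiolactone carbonyl), S2, C3, C3a, C4–C7, C7a, side-chain carbinol C1′. The enabling feature is that C3a and C7a are neighbouring carbons of the benzene ring. They carry the acidifiable carbon C3 and the acyl carbon C1, which are already joined through S2, and the C7 oxygen beside C7a can polarise an aryne.
- Retrosynthesis: cut the C4–O bond (late para-oxidation of the C7 phenol), then the C1′ configuration (inversion/reduction of a ketone), then C3–C3a and C7a–C1 together (aryne annulation). This leads to a 3-methoxy-4-prenyl silylaryl triflate and an S-(2-oxoheptyl) thiocarbonate.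
- Forward: the aryne precursor is made from 4-bromo-3-methoxyphenol and prenyl bromide, and the thiocarbonate from pentylmagnesium bromide, a chloroacetyl Weinreb amide, NaSH and ethyl chloroformate. The benzene ring is bought, and the thiolactone, the only ring made, closes in the annulation.
- Stereochemistry: asymmetric transfer hydrogenation with dynamic kinetic resolution sets C3 (S) and C1′ (S). A Mitsunobu inversion then turns C1′ into R, giving the (3S,1′R) target; C3 is not touched afterwards.

Key step: step 9

Assumption: the transfer hydrogenation is taken to follow the polar Felkin–Anh preference (C–S bond anti to the incoming hydride, as in the reduction of benzoin to the like diol), with the catalyst reading C3 in the place of the aryl group of an aryl ketone, and the route is written for the catalyst enantiomer that gives the 1′S carbinol; the like (3S,1′S) alcohol is therefore expected and the unlike target configuration is reached by inversion at C1′.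

**Route**

Step 1
Reactants: 1 4-bromo-3-methoxyphenol
Product: 2 4-bromo-3-methoxyphenyl N,N-diethylcarbamate
Conditions: Et2NCOCl, K2CO3, MeCN, reflux
Reagents that add atoms: N,N-diethylcarbamoyl chloride, CCN(CC)C(Cl)=O
Why: O-carbamoylation of the phenoxide gives a group that protects the phenol from the organolithium steps and later directs the ortho-metalation.

Step 2
Reactants: 2 4-bromo-3-methoxyphenyl N,N-diethylcarbamate; 3 1-bromo-3-methylbut-2-ene (prenyl bromide)
Product: 5 3-methoxy-4-(3-methylbut-2-enyl)phenyl N,N-diethylcarbamate, via aryllithium 4 (not isolated)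
Conditions: n-BuLi, THF, −78 °C; CuBr·SMe2 (10 mol %), prenyl bromide, −78 → 0 °C
Reagents that add atoms: none
Why: Bromine–lithium exchange should be faster at −78 °C than attack on or ortho-deprotonation of the diethylcarbamate, and the copper-catalysed allylic substitution of prenyl bromide takes place at its primary carbon to give the linear prenyl arene.

Step 3
Reactants: 5 3-methoxy-4-(3-methylbut-2-enyl)phenyl N,N-diethylcarbamate
Product: 7 3-methoxy-4-(3-methylbut-2-enyl)-2-(trimethylsilyl)phenyl N,N-diethylcarbamate, via ortho-lithiated carbamate 6 (not isolated)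
Conditions: s-BuLi, TMEDA, THF, −78 °C; TMSCl, −78 °C → rt
Reagents that add atoms: chlorotrimethylsilane, C[Si](C)(C)Cl
Why: Directed ortho-metalation occurs at the carbon flanked by the carbamate and the methoxy group, which both activate it, and the anion is silylated at −78 °C before the anionic Fries shift can set in.

Step 4
Reactants: 7 3-methoxy-4-(3-methylbut-2-enyl)-2-(trimethylsilyl)phenyl N,N-diethylcarbamate
Product: 8 3-methoxy-4-(3-methylbut-2-enyl)-2-(trimethylsilyl)phenol
Conditions: LiAlH4, THF, 0 °C → reflux; aqueous work-up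
Reagents that add atoms: none
Why: Hydride reduction of the aryl carbamate should release the phenol (the carbamoyl carbon leaves as the N-methyl amine) without affecting the aryl silane or the trisubstituted alkene, and it avoids the acid that would protodesilylate this electron-rich aryl silane.

Step 5
Reactants: 8 3-methoxy-4-(3-methylbut-2-enyl)-2-(trimethylsilyl)phenol
Product: 9 3-methoxy-4-(3-methylbut-2-enyl)-2-(trimethylsilyl)phenyl trifluoromethanesulfonate
Conditions: Tf2O, pyridine, CH2Cl2, 0 °C
Reagents that add atoms: trifluoromethanesulfonic anhydride, O=S(=O)(OS(=O)(=O)C(F)(F)F)C(F)(F)F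
Why: Standard O-triflation of the ortho-silyl phenol completes the ortho-silylaryl triflate that releases the aryne with fluoride.

Step 6
Reactants: 10 pentylmagnesium bromide; 11 2-chloro-N-methoxy-N-methylacetamide
Product: 12 1-chloroheptan-2-one
Conditions: THF, 0 °C; aq. HCl
Reagents that add atoms: none
Why: Weinreb ketone synthesis, in which the Grignard reagent adds once to the N-methoxy-N-methylamide and the chelated adduct gives the chloromethyl ketone only on acidic work-up.

Step 7
Reactants: 12 1-chloroheptan-2-one
Product: 13 1-sulfanylheptan-2-one (handled as its monomer–dithianediol dimer mixture)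
Conditions: NaSH (excess), EtOH/H2O, 0 °C; dilute acid
Reagents that add atoms: sodium hydrosulfide, [Na+].[SH-]
Why: SN2 displacement of the activated α-chloride by hydrosulfide, run cold with excess NaSH to suppress formation of the symmetrical sulfide.

Step 8
Reactants: 13 1-sulfanylheptan-2-one; 14 ethyl chloroformate
Product: 15 O-ethyl S-(2-oxoheptyl) carbonothioate
Conditions: NaHCO3, CH2Cl2/H2O, 0 °C
Reagents that add atoms: none
Why: Chemoselective S-acylation of the thiolate by the chloroformate under Schotten–Baumann conditions gives the thiocarbonate.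

Step 9
Reactants: 9 3-methoxy-4-(3-methylbut-2-enyl)-2-(trimethylsilyl)phenyl trifluoromethanesulfonate; 15 O-ethyl S-(2-oxoheptyl) carbonothioate (1.5 equiv)
Product: 17 racemic 3-hexanoyl-7-methoxy-6-(3-methylbut-2-enyl)-2-benzothiophen-1(3H)-one, via aryne 16 (not isolated)
Conditions: CsF (3 equiv), MeCN, 25 → 50 °C; then AcOH
Reagents that add atoms: none
Why: Proposed new method: CsF strips the silyl group of 9 to give aryne 16 and deprotonates the methylene of 15 (flanked by the ketone and the acylated sulfur); the carbanion adds to the aryne carbon remote from the methoxy group (C3–C3a), which leaves the aryl anion at C7a beside the inductively stabilising C7–O bond. This anion attacks the thiocarbonate carbonyl five atoms away and ethoxide is expelled (directly, or after reversible loss and return of the thiolate onto the ethyl ester), so the thiolactone closes by 5-exo-trig acyl substitution (C7a–C1). The closest known reactions are the fluoride-mediated aryne acyl-alkylation of β-keto esters and aryne annulations in which the aryl anion is acylated by a tethered ester. Chemoselectivity requires the five-membered attack on the thiocarbonate to outrun both the four-membered attack on the ketone (acyl-alkylation) and protonation, which the S2 bridge secures by holding the acyl carbon at the right distance. Regioselectivity rests on the C7 methoxy group with C4 left as C–H, the O-ethyl group is chosen so that attack of the enolate oxygen on the thiocarbonate is reversible, and the product should rest as its stabilised C3 enolate until the acidic quench. C3 is formed racemic and stays labile, so no stereocontrol is asked of this step.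

Step 10
Reactants: 17 racemic 3-hexanoyl-7-methoxy-6-(3-methylbut-2-enyl)-2-benzothiophen-1(3H)-one
Product: 18 (3S)-3-[(1S)-1-hydroxyhexyl]-7-methoxy-6-(3-methylbut-2-enyl)-2-benzothiophen-1(3H)-one
Conditions: RuCl(TsDPEN)(p-cymene) (2 mol %, the enantiomer that furnishes 18), HCO2H/Et3N (5:2), CH2Cl2, 30 °C
Reagents that add atoms: none
Why: Noyori–Ikariya asymmetric transfer hydrogenation with dynamic kinetic resolution, in which C3 epimerises through the enol in the amine buffer, the catalyst is expected to deliver hydride to the face that gives the 1′S carbinol, and the C3 enantiomer that can hold its C–S bond anti to the incoming hydride (polar Felkin–Anh) reacts faster, so the like (3S,1′S) alcohol should result.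

Step 11
Reactants: 18 (3S)-3-[(1S)-1-hydroxyhexyl]-7-methoxy-6-(3-methylbut-2-enyl)-2-benzothiophen-1(3H)-one
Product: 19 (3S)-3-[(1R)-1-(chloroacetoxy)hexyl]-7-methoxy-6-(3-methylbut-2-enyl)-2-benzothiophen-1(3H)-one
Conditions: ClCH2CO2H, PPh3, DIAD, THF, 0 °C → rt
Reagents that add atoms: chloroacetic acid, OC(=O)CCl
Why: Mitsunobu reaction in which the acidic chloroacetate displaces the alkoxyphosphonium group by SN2, inverting C1′ from S to R while C3 is untouched.

Step 12
Reactants: 19 (3S)-3-[(1R)-1-(chloroacetoxy)hexyl]-7-methoxy-6-(3-methylbut-2-enyl)-2-benzothiophen-1(3H)-one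
Product: 20 (3S)-3-[(1R)-1-(chloroacetoxy)hexyl]-7-hydroxy-6-(3-methylbut-2-enyl)-2-benzothiophen-1(3H)-one
Conditions: BCl3, CH2Cl2, −78 → −20 °C; cold aq. NaHCO3
Reagents that add atoms: none
Why: BCl3 chelates between the thiolactone carbonyl and the neighbouring C7 methoxy group and cleaves only this methyl ether, and because the alcohol is acylated no HCl is released in the cold, which spares the prenyl group.

Step 13
Reactants: 20 (3S)-3-[(1R)-1-(chloroacetoxy)hexyl]-7-hydroxy-6-(3-methylbut-2-enyl)-2-benzothiophen-1(3H)-one
Product: 21 (3S)-7-hydroxy-3-[(1R)-1-hydroxyhexyl]-6-(3-methylbut-2-enyl)-2-benzothiophen-1(3H)-one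
Conditions: thiourea, NaHCO3, EtOH/THF, 40 °C
Reagents that add atoms: none
Why: Thiourea displaces the chloride and the isothiouronium nitrogen cyclises onto the ester carbonyl, which releases the alcohol under near-neutral conditions that should leave the thiolactone and C3 unchanged.

Step 14
Reactants: 21 (3S)-7-hydroxy-3-[(1R)-1-hydroxyhexyl]-6-(3-methylbut-2-enyl)-2-benzothiophen-1(3H)-one
Product: 23 asperglaucin A [(3S)-4,7-dihydroxy-3-[(1R)-1-hydroxyhexyl]-6-(3-methylbut-2-enyl)-2-benzothiophen-1(3H)-one], via quinone 22 (not isolated)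
Conditions: (KSO3)2NO (2.5 equiv), KH2PO4, acetone/H2O, 0 °C; then aq. Na2S2O4
Reagents that add atoms: potassium nitrosodisulfonate, [K+].[K+].[O]N(S(=O)(=O)[O-])S(=O)(=O)[O-]
Why: Teuber oxidation, in which the nitroxyl radical abstracts the phenolic hydrogen and a second equivalent couples at the free para position C4 to give the para-quinone, which is reduced in the same flask to the hydroquinone before C3 can tautomerise.

**Compound list**

1 | 4-bromo-3-methoxyphenol | COc1cc(O)ccc1Br | starting material
2 | 4-bromo-3-methoxyphenyl N,N-diethylcarbamate | CCN(CC)C(=O)Oc1ccc(Br)c(OC)c1 | intermediate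
3 | 1-bromo-3-methylbut-2-ene (prenyl bromide) | CC(C)=CCBr | starting material
4 | [4-(diethylcarbamoyloxy)-2-methoxyphenyl]lithium | CCN(CC)C(=O)Oc1ccc([Li])c(OC)c1 | intermediate
5 | 3-methoxy-4-(3-methylbut-2-enyl)phenyl N,N-diethylcarbamate | CCN(CC)C(=O)Oc1ccc(CC=C(C)C)c(OC)c1 | intermediate
6 | [6-(diethylcarbamoyloxy)-2-methoxy-3-(3-methylbut-2-enyl)phenyl]lithium | CCN(CC)C(=O)Oc1ccc(CC=C(C)C)c(OC)c1[Li] | intermediate
7 | 3-methoxy-4-(3-methylbut-2-enyl)-2-(trimethylsilyl)phenyl N,N-diethylcarbamate | CCN(CC)C(=O)Oc1ccc(CC=C(C)C)c(OC)c1[Si](C)(C)C | intermediate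
8 | 3-methoxy-4-(3-methylbut-2-enyl)-2-(trimethylsilyl)phenol | COc1c(CC=C(C)C)ccc(O)c1[Si](C)(C)C | intermediate
9 | 3-methoxy-4-(3-methylbut-2-enyl)-2-(trimethylsilyl)phenyl trifluoromethanesulfonate | COc1c(CC=C(C)C)ccc(OS(=O)(=O)C(F)(F)F)c1[Si](C)(C)C | intermediate
10 | pentylmagnesium bromide | CCCCC[Mg]Br | starting material
11 | 2-chloro-N-methoxy-N-methylacetamide | CON(C)C(=O)CCl | starting material
12 | 1-chloroheptan-2-one | CCCCCC(=O)CCl | intermediate
13 | 1-sulfanylheptan-2-one | CCCCCC(=O)CS | intermediate
14 | ethyl chloroformate | CCOC(=O)Cl | starting material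
15 | O-ethyl S-(2-oxoheptyl) carbonothioate | CCCCCC(=O)CSC(=O)OCC | intermediate
16 | 3-methoxy-4-(3-methylbut-2-enyl)benzyne (1,2-didehydro arene) | COC1=C(CC=C(C)C)C=CC#C1 | intermediate
17 | racemic 3-hexanoyl-7-methoxy-6-(3-methylbut-2-enyl)-2-benzothiophen-1(3H)-one (C3 labile) | CCCCCC(=O)C1SC(=O)c2c(OC)c(CC=C(C)C)ccc21 | intermediate
18 | (3S)-3-[(1S)-1-hydroxyhexyl]-7-methoxy-6-(3-methylbut-2-enyl)-2-benzothiophen-1(3H)-one | CCCCC[C@H](O)[C@H]1SC(=O)c2c(OC)c(CC=C(C)C)ccc21 | intermediate
19 | (3S)-3-[(1R)-1-(chloroacetoxy)hexyl]-7-methoxy-6-(3-methylbut-2-enyl)-2-benzothiophen-1(3H)-one | CCCCC[C@@H](OC(=O)CCl)[C@H]1SC(=O)c2c(OC)c(CC=C(C)C)ccc21 | intermediate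
20 | (3S)-3-[(1R)-1-(chloroacetoxy)hexyl]-7-hydroxy-6-(3-methylbut-2-enyl)-2-benzothiophen-1(3H)-one | CCCCC[C@@H](OC(=O)CCl)[C@H]1SC(=O)c2c(O)c(CC=C(C)C)ccc21 | intermediate
21 | (3S)-7-hydroxy-3-[(1R)-1-hydroxyhexyl]-6-(3-methylbut-2-enyl)-2-benzothiophen-1(3H)-one | CCCCC[C@@H](O)[C@H]1SC(=O)c2c(O)c(CC=C(C)C)ccc21 | intermediate
22 | (3S)-3-[(1R)-1-hydroxyhexyl]-6-(3-methylbut-2-enyl)-2-benzothiophene-1,4,7(3H)-trione | CCCCC[C@@H](O)[C@H]1SC(=O)C2=C1C(=O)C=C(CC=C(C)C)C2=O | intermediate
23 | asperglaucin A, (3S)-4,7-dihydroxy-3-[(1R)-1-hydroxyhexyl]-6-(3-methylbut-2-enyl)-2-benzothiophen-1(3H)-one | CCCCC[C@@H](O)[C@H]1SC(=O)c2c(O)c(CC=C(C)C)cc(O)c21 | target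

**Step count and risks**

Total: 14 steps. Longest linear sequence: 11 steps (steps 1–5 and 9–14); steps 6–8 form the second branch.

Steps most likely to fail:

1. Step 9 (aryne annulation).
   - What may go wrong: migration of the ethoxycarbonyl group from sulfur to the enolate oxygen of 15, or attack of fluoride or ethoxide on the thiocarbonate, would release thiolates that add to the aryne through sulfur. The C7a aryl anion may be protonated before it closes the ring, and the acidic product enolate may be arylated a second time.
   - Fallback (known chemistry): it leaves the aryne, sets out from carbamate 5 and comes back at ketone 17. Anionic ortho-Fries rearrangement (s-BuLi, TMEDA, THF, −78 °C → rt) moves the carbamoyl group to the carbon between the two oxygens and should give N,N-diethyl-2-hydroxy-6-methoxy-5-(3-methylbut-2-enyl)benzamide F1. Triflation (Tf2O, pyridine, CH2Cl2) gives 2-(diethylcarbamoyl)-3-methoxy-4-(3-methylbut-2-enyl)phenyl trifluoromethanesulfonate F2. Suzuki methylation (trimethylboroxine, Pd(PPh3)4, K2CO3, dioxane, 100 °C) gives N,N-diethyl-2-methoxy-6-methyl-3-(3-methylbut-2-enyl)benzamide F3. Lateral lithiation of the methyl group (LiN(i-Pr)2, THF, −78 °C), sulfuration with S8 and acid-promoted N-to-S acyl transfer (TsOH, PhMe, 80 °C) give 7-methoxy-6-(3-methylbut-2-enyl)-2-benzothiophen-1(3H)-one F4. Aldol addition of its C3 enolate (LiN(SiMe3)2, THF, −78 °C) to hexanal gives racemic 3-(1-hydroxyhexyl)-7-methoxy-6-(3-methylbut-2-enyl)-2-benzothiophen-1(3H)-one F5 as a diastereomer mixture, and Dess–Martin oxidation of this alcohol returns to 17.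

2. Step 10 (transfer hydrogenation).
   - What may go wrong: weak facial or diastereomeric discrimination in the hydride transfer, epimerisation at C3 that is slow relative to reduction, inhibition of the ruthenium hydride by sulfur, or transfer of the thiolactone acyl group to the new hydroxyl.
   - Fallback: an enzymatic dynamic reductive kinetic resolution, setting out from 17 and coming back at 18. A screened NADPH-dependent ketoreductase with glucose/glucose dehydrogenase recycling (phosphate buffer pH 7, DMSO cosolvent, 30 °C) is used, the spontaneous epimerisation of C3 feeding the faster-reacting enantiomer; no new compound arises.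

3. Step 14 (Teuber oxidation).
   - What may go wrong: hydrogen abstraction from the hydrogen-bonded, acyl-deactivated phenol by the nitroxyl radical may be slow, and the quinone may tautomerise at C3 with loss of configuration before it is reduced.
   - Fallback: a two-electron oxidative dearomatisation, setting out from 21 and coming back at quinone 22. PhI(OAc)2 (2.2 equiv) in MeOH at 0 °C should give the quinone monoketal (3S)-3-[(1R)-1-hydroxyhexyl]-4,4-dimethoxy-6-(3-methylbut-2-enyl)-2-benzothiophene-1,7(3H,4H)-dione F6. Mild hydrolysis (aq. oxalic acid, acetone, 0 °C) gives 22, which is reduced at once with Na2S2O4 to 23.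

**Further compounds**

F1 | step 9 | N,N-diethyl-2-hydroxy-6-methoxy-5-(3-methylbut-2-enyl)benzamide | CCN(CC)C(=O)c1c(O)ccc(CC=C(C)C)c1OC
F2 | step 9 | 2-(diethylcarbamoyl)-3-methoxy-4-(3-methylbut-2-enyl)phenyl trifluoromethanesulfonate | CCN(CC)C(=O)c1c(OS(=O)(=O)C(F)(F)F)ccc(CC=C(C)C)c1OC
F3 | step 9 | N,N-diethyl-2-methoxy-6-methyl-3-(3-methylbut-2-enyl)benzamide | CCN(CC)C(=O)c1c(C)ccc(CC=C(C)C)c1OC
F4 | step 9 | 7-methoxy-6-(3-methylbut-2-enyl)-2-benzothiophen-1(3H)-one | COc1c(CC=C(C)C)ccc2CSC(=O)c12
F5 | step 9 | racemic 3-(1-hydroxyhexyl)-7-methoxy-6-(3-methylbut-2-enyl)-2-benzothiophen-1(3H)-one (diastereomer mixture) | CCCCCC(O)C1SC(=O)c2c(OC)c(CC=C(C)C)ccc21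
F0 | step 10 | none | none
F6 | step 14 | (3S)-3-[(1R)-1-hydroxyhexyl]-4,4-dimethoxy-6-(3-methylbut-2-enyl)-2-benzothiophene-1,7(3H,4H)-dione | CCCCC[C@@H](O)[C@H]1SC(=O)C2=C1C(OC)(OC)C=C(CC=C(C)C)C2=O
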